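**Plan**
1. Retrosynthesis: cut the interflavan bond C4(upper unit)–C6(lower unit); before that, cut the two Si–O bonds of a diisopropylsilylene tether that joins O3 of the upper unit to O7 of the lower unit; cut each flavan at C2–aryl (chromone + arylboronic acid).
2. Enabling feature: the upper 3-OH is cis-vicinal to the new bond and the lower 7-OH is ortho to C6, so O3–C3–C4–C6–C7–O7 plus one silicon atom make a seven-membered ring. Upper C4 is benzylic, ortho/para to ring oxygen O1 and 7-O of ring A (easy cation); lower C6 is ortho/para to O7 and O1 (good nucleophile).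
3. Forward: two chromones from gallacetophenone; ring C of each unit by Rh-catalysed asymmetric 1,4-addition with antipodal ligands (sets C2), Rubottom hydroxylation (2,3-trans), NaBH4.
4. Upper unit: 4-OH to 4-SBn (epimer mixture). Lower unit: 4-OBn ether, C3 inverted by oxidation and bulky-hydride reduction to the all-cis pattern, 7-O-allyl removed.
5. Silicon tether, then silver-triggered stereoconvergent intramolecular Friedel–Crafts closure sets upper C4 (3,4-cis) and the C6 regiochemistry; fluoride, then hydrogenolysis.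
6. Stereochemistry: C2 from the catalyst; C3 from the C2 aryl group; lower C4 and C3 from anti attack of nucleophile and hydride; upper C4 from the tether.

Key step: step 18

Assumption: the rhodium/bisphosphine catalyst is taken to follow the usual cyclic-enone model, the (R)-ligand giving (2R)-flavanone 6 and the (S)-ligand (2S)-flavanone 16; if the sense is the reverse, the two ligand antipodes are exchanged.
Remark: C4 of 11, 25 and 26 is an epimer mixture, written without configuration and used as such.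

**Route**

Step 1
Reactants: 1 2',3',4'-trihydroxyacetophenone (gallacetophenone)
Product: 2 1-[3,4-bis(benzyloxy)-2-hydroxyphenyl]ethanone
Conditions: BnBr (2.1 equiv), K2CO3, DMF, 25 °C
Reagents that add atoms: benzyl bromide BrCc1ccccc1
Why: Williamson etherification; the 2-OH, hydrogen-bonded to the acetyl group, is the least reactive and should stay free.

Step 2
Reactants: 2 1-[3,4-bis(benzyloxy)-2-hydroxyphenyl]ethanone
Product: 4 7,8-bis(benzyloxy)-4H-chromen-4-one, via enaminone 3 (not isolated)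
Conditions: DMF-DMA, 95 °C; then conc. HCl, CH2Cl2, 40 °C
Reagents that add atoms: N,N-dimethylformamide dimethyl acetal COC(OC)N(C)C
Why: Enaminone formation at the acetyl methyl group followed by acid-mediated cyclocondensation with loss of dimethylamine is the standard chromone synthesis from 2-hydroxyacetophenones.

Step 3
Reactants: 4 7,8-bis(benzyloxy)-4H-chromen-4-one; 5 4-(benzyloxy)phenylboronic acid
Product: 6 (2R)-7,8-bis(benzyloxy)-2-[4-(benzyloxy)phenyl]chroman-4-one
Conditions: [Rh(OH)(cod)]2 (3 mol%), (R)-MeO-F12-BIPHEP (7 mol%), CH2Cl2/H2O 10:1, 30 °C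
Reagents that add atoms: none
Why: Rhodium-catalysed asymmetric 1,4-addition of an arylboronic acid to a chromone (Hayashi–Miyaura type); the chiral bisphosphine selects the face of C2, and the base-free two-phase medium should suppress ring opening of the flavanone.

Step 4
Reactants: 6 (2R)-7,8-bis(benzyloxy)-2-[4-(benzyloxy)phenyl]chroman-4-one
Product: 9 (2S,3S)-7,8-bis(benzyloxy)-2-[4-(benzyloxy)phenyl]-3-hydroxychroman-4-one, via silyl enol ether 7 (not isolated), via 3-silyloxy ketone 8 (not isolated)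
Conditions: TMSOTf, Et3N, CH2Cl2, 0 °C; then DMDO, acetone, −40 °C; then aq. citric acid, THF
Reagents that add atoms: dimethyldioxirane CC1(C)OO1
Why: Rubottom oxidation; soft enolisation avoids retro-oxa-Michael opening, and the oxidant should attack the enol ether face anti to the C2 aryl group to give the 2,3-trans hydroxy ketone.

Step 5
Reactants: 9 (2S,3S)-7,8-bis(benzyloxy)-2-[4-(benzyloxy)phenyl]-3-hydroxychroman-4-one
Product: 10 (2S,3R,4S)-7,8-bis(benzyloxy)-2-[4-(benzyloxy)phenyl]chroman-3,4-diol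
Conditions: NaBH4, THF/MeOH, 0 °C
Reagents that add atoms: none
Why: Borohydride reduction of a 2,3-trans dihydroflavonol, expected to give mainly the 3,4-trans diol by pseudo-axial hydride attack; the C4 configuration is erased in step 18.

Step 6
Reactants: 10 (2S,3R,4S)-7,8-bis(benzyloxy)-2-[4-(benzyloxy)phenyl]chroman-3,4-diol
Product: 11 (2S,3S)-4-(benzylsulfanyl)-7,8-bis(benzyloxy)-2-[4-(benzyloxy)phenyl]chroman-3-ol (C4 epimer mixture)
Conditions: BnSH (5 equiv), BF3·OEt2 (0.2 equiv), CH2Cl2, −30 °C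
Reagents that add atoms: benzyl mercaptan SCc1ccccc1
Why: Acid-catalysed SN1 thiolysis of the benzylic 4-OH (thioacidolysis of a flavan-3,4-diol); only C4 ionises, so the 3-OH stays free for the tether.

Step 7
Reactants: 1 2',3',4'-trihydroxyacetophenone (gallacetophenone)
Product: 12 1-[4-(allyloxy)-2,3-dihydroxyphenyl]ethanone
Conditions: allyl bromide (1.05 equiv), Li2CO3, DMF, 50 °C
Reagents that add atoms: allyl bromide C=CCBr
Why: Regioselective Williamson etherification; the 4-OH para to the acetyl group is the most acidic and should react first with a weak base.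

Step 8
Reactants: 12 1-[4-(allyloxy)-2,3-dihydroxyphenyl]ethanone
Product: 13 1-[4-(allyloxy)-3-(benzyloxy)-2-hydroxyphenyl]ethanone
Conditions: BnBr (1.05 equiv), K2CO3, acetone, 40 °C
Reagents that add atoms: benzyl bromide BrCc1ccccc1
Why: Williamson etherification of the 3-OH, the chelated 2-OH again staying free.

Step 9
Reactants: 13 1-[4-(allyloxy)-3-(benzyloxy)-2-hydroxyphenyl]ethanone
Product: 15 7-(allyloxy)-8-(benzyloxy)-4H-chromen-4-one, via enaminone 14 (not isolated)
Conditions: DMF-DMA, 95 °C; then conc. HCl, CH2Cl2, 40 °C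
Reagents that add atoms: N,N-dimethylformamide dimethyl acetal COC(OC)N(C)C
Why: Same enaminone cyclocondensation to a chromone as in step 2; the allyl aryl ether tolerates both stages.

Step 10
Reactants: 15 7-(allyloxy)-8-(benzyloxy)-4H-chromen-4-one; 5 4-(benzyloxy)phenylboronic acid
Product: 16 (2S)-7-(allyloxy)-8-(benzyloxy)-2-[4-(benzyloxy)phenyl]chroman-4-one
Conditions: [Rh(OH)(cod)]2 (3 mol%), (S)-MeO-F12-BIPHEP (7 mol%), CH2Cl2/H2O 10:1, 30 °C
Reagents that add atoms: none
Why: Rhodium-catalysed asymmetric 1,4-addition (Hayashi–Miyaura type) with the antipodal ligand sets the opposite C2 configuration; the enone should insert much faster than the isolated allyl ether.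

Step 11
Reactants: 16 (2S)-7-(allyloxy)-8-(benzyloxy)-2-[4-(benzyloxy)phenyl]chroman-4-one
Product: 19 (2R,3R)-7-(allyloxy)-8-(benzyloxy)-2-[4-(benzyloxy)phenyl]-3-hydroxychroman-4-one, via silyl enol ether 17 (not isolated), via 3-silyloxy ketone 18 (not isolated)
Conditions: TMSOTf, Et3N, CH2Cl2, 0 °C; then DMDO (1.05 equiv), acetone, −40 °C; then aq. citric acid, THF
Reagents that add atoms: dimethyldioxirane CC1(C)OO1
Why: Rubottom oxidation anti to the C2 aryl group gives the 2,3-trans hydroxy ketone; the electron-rich silyl enol ether should be oxidised far faster than the allyl ether.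

Step 12
Reactants: 19 (2R,3R)-7-(allyloxy)-8-(benzyloxy)-2-[4-(benzyloxy)phenyl]-3-hydroxychroman-4-one
Product: 20 (2R,3S,4R)-7-(allyloxy)-8-(benzyloxy)-2-[4-(benzyloxy)phenyl]chroman-3,4-diol
Conditions: NaBH4, THF/MeOH, 0 °C
Reagents that add atoms: none
Why: Borohydride reduction with pseudo-axial hydride attack should give the all-equatorial 2,3-trans-3,4-trans diol, placing the C4 oxygen on the α face as the target requires.

Step 13
Reactants: 20 (2R,3S,4R)-7-(allyloxy)-8-(benzyloxy)-2-[4-(benzyloxy)phenyl]chroman-3,4-diol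
Product: 21 (2R,3S,4R)-7-(allyloxy)-4,8-bis(benzyloxy)-2-[4-(benzyloxy)phenyl]chroman-3-ol
Conditions: BnOH (10 equiv), BF3·OEt2 (0.2 equiv), CH2Cl2, −30 °C
Reagents that add atoms: benzyl alcohol OCc1ccccc1
Why: Acid-catalysed SN1 etherification of the benzylic 4-OH only; capture of the cation anti to the 3-OH (also the thermodynamic diequatorial product) should keep the 4α configuration, and any 4-epimer is removed by chromatography.

Step 14
Reactants: 21 (2R,3S,4R)-7-(allyloxy)-4,8-bis(benzyloxy)-2-[4-(benzyloxy)phenyl]chroman-3-ol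
Product: 22 (2R,4R)-7-(allyloxy)-4,8-bis(benzyloxy)-2-[4-(benzyloxy)phenyl]chroman-3-one
Conditions: Dess–Martin periodinane, CH2Cl2, 0 to 25 °C
Reagents that add atoms: none
Why: Dess–Martin oxidation under near-neutral conditions, as used for flavan-3-ols; the 2,4-cis diequatorial ketone is also the thermodynamically preferred arrangement, so C2 and C4 should hold.

Step 15
Reactants: 22 (2R,4R)-7-(allyloxy)-4,8-bis(benzyloxy)-2-[4-(benzyloxy)phenyl]chroman-3-one
Product: 23 (2R,3R,4R)-7-(allyloxy)-4,8-bis(benzyloxy)-2-[4-(benzyloxy)phenyl]chroman-3-ol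
Conditions: LiBH(s-Bu)3, THF, −78 °C; then H2O
Reagents that add atoms: none
Why: Bulky-hydride ketone reduction; equatorial attack from the face opposite the two flanking α substituents (2-aryl and 4-benzyloxy) should give the axial 3α-OH, i.e. the all-cis pattern, as in the known catechin-to-epicatechin inversion.

Step 16
Reactants: 23 (2R,3R,4R)-7-(allyloxy)-4,8-bis(benzyloxy)-2-[4-(benzyloxy)phenyl]chroman-3-ol
Product: 24 (2R,3R,4R)-4,8-bis(benzyloxy)-2-[4-(benzyloxy)phenyl]chroman-3,7-diol
Conditions: Pd(PPh3)4 (5 mol%), morpholine (10 equiv), THF, 25 °C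
Reagents that add atoms: none
Why: Tsuji–Trost-type deallylation of the aryl allyl ether with an amine scavenger under neutral conditions frees only the 7-OH; benzyl ethers and the benzylic 4-benzyloxy group are inert.

Step 17
Reactants: 11 (2S,3S)-4-(benzylsulfanyl)-7,8-bis(benzyloxy)-2-[4-(benzyloxy)phenyl]chroman-3-ol; 24 (2R,3R,4R)-4,8-bis(benzyloxy)-2-[4-(benzyloxy)phenyl]chroman-3,7-diol
Product: 26 diisopropylsilanediyl bis-ether joining O3 of 11 to O7 of 24, via chlorosilane 25 (not isolated)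
Conditions: 11, i-Pr2SiCl2 (3 equiv), imidazole, CH2Cl2, 0 to 25 °C, excess silane removed in vacuo; then 24 (1.0 equiv), imidazole, DMAP (cat.), DMF, 25 °C
Reagents that add atoms: dichlorodiisopropylsilane CC(C)[Si](Cl)(Cl)C(C)C
Why: Stepwise substitution at silicon (mixed silaketal formation); excess dichlorosilane prevents symmetrical coupling of 11, and the phenol of 24 should react in preference to its hindered axial 3-OH.

Step 18
Reactants: 26 diisopropylsilanediyl bis-ether joining O3 of 11 to O7 of 24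
Product: 27 cyclic 3(upper)-O,7(lower)-O-diisopropylsilylene derivative of 28 (upper unit 2,3-trans-3,4-cis; lower unit all-cis)
Conditions: AgOTf (2.5 equiv), 2,6-di-tert-butyl-4-methylpyridine (3 equiv), 4 Å MS, CH2Cl2 (0.002 M), −40 to 0 °C
Reagents that add atoms: none
Why: Proposed new method: AgOTf abstracts the benzylthiolate from C4 of either epimer of 26 to give one planar benzylic cation stabilised by the ring oxygen O1 (ortho) and the 7-benzyloxy group (para) of the upper ring A, and C6 of the lower ring A (ortho to the silylated O7, para to its ring oxygen) captures it in an intramolecular Friedel–Crafts alkylation, the hindered pyridine taking up the proton on rearomatisation. The closest known reaction types are the silver-promoted intermolecular coupling of flavan-4-yl thioethers with phenolic flavans and the temporary silicon tether used to deliver a nucleophile from a neighbouring oxygen to a cationic centre. The ring closed is the seven-membered 1,3-dioxa-2-silepine O3–Si–O7–C7–C6–C4–C3, a seven-membered closure in which the attacking arene bond C6=C7 lies inside the new ring and the π system that stabilises the cation lies outside it. The only new stereocentre, upper C4, is controlled by the tether: the five-atom chain anchored on the α-oxygen at C3 can place C6 only over the α face of the cation, so the 3,4-cis bond should form whatever the configuration of the thioether (stereoconvergent), against the usual preference of the untethered reaction for attack anti to the 3-oxygen. Attack at C6 rather than C5 or oxygen follows from the anchor at O7, whose other ortho position C8 is substituted; the thiophilic, buffered activation spares the benzylic 4-benzyloxy group of the lower unit, and high dilution suppresses intermolecular coupling.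

Step 19
Reactants: 27 cyclic 3(upper)-O,7(lower)-O-diisopropylsilylene derivative of 28
Product: 28 (2R,3R,4R)-4,8-bis(benzyloxy)-2-[4-(benzyloxy)phenyl]-6-{(2S,3R,4R)-7,8-bis(benzyloxy)-2-[4-(benzyloxy)phenyl]-3-hydroxychroman-4-yl}chroman-3,7-diol
Conditions: Bu4NF (2.2 equiv), AcOH (2.5 equiv), THF, 0 °C
Reagents that add atoms: none
Why: Fluoride cleavage of both Si–O bonds of the silaketal; buffering with acetic acid keeps the freed 7-phenol from expelling the para-benzylic 4-benzyloxy group through a quinone methide.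

Step 20
Reactants: 28 (2R,3R,4R)-4,8-bis(benzyloxy)-2-[4-(benzyloxy)phenyl]-6-{(2S,3R,4R)-7,8-bis(benzyloxy)-2-[4-(benzyloxy)phenyl]-3-hydroxychroman-4-yl}chroman-3,7-diol
Product: 29 ent-oritin-(4α→6)-epioritin-4α-ol, (2R,3R,4R)-6-[(2S,3R,4R)-3,7,8-trihydroxy-2-(4-hydroxyphenyl)chroman-4-yl]-2-(4-hydroxyphenyl)chroman-3,4,7,8-tetrol
Conditions: H2 (1 atm), Pd(OH)2/C, THF/MeOH, 25 °C; filtration under argon, lyophilisation
Reagents that add atoms: none
Why: Neutral catalytic hydrogenolysis of the six O–CH2Ph bonds; at the lower C4 ether the unhindered phenylmethyl C–O bond should cleave rather than the ring C4–O bond on the crowded, fully substituted ring A, and the resulting benzylic alcohol should resist further hydrogenolysis without acid.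

**Compound list**
1 | 2',3',4'-trihydroxyacetophenone (gallacetophenone) | CC(=O)c1ccc(O)c(O)c1O | starting material
2 | 1-[3,4-bis(benzyloxy)-2-hydroxyphenyl]ethanone | CC(=O)c1ccc(OCc2ccccc2)c(OCc2ccccc2)c1O | intermediate
3 | (E)-1-[3,4-bis(benzyloxy)-2-hydroxyphenyl]-3-(dimethylamino)prop-2-en-1-one | CN(C)/C=C/C(=O)c1ccc(OCc2ccccc2)c(OCc2ccccc2)c1O | intermediate
4 | 7,8-bis(benzyloxy)-4H-chromen-4-one | O=c1ccoc2c1ccc(OCc1ccccc1)c2OCc1ccccc1 | intermediate
5 | 4-(benzyloxy)phenylboronic acid | OB(O)c1ccc(OCc2ccccc2)cc1 | starting material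
6 | (2R)-7,8-bis(benzyloxy)-2-[4-(benzyloxy)phenyl]chroman-4-one | O=C1C[C@H](c2ccc(OCc3ccccc3)cc2)Oc2c1ccc(OCc1ccccc1)c2OCc1ccccc1 | intermediate
7 | (2R)-7,8-bis(benzyloxy)-2-[4-(benzyloxy)phenyl]-4-(trimethylsilyloxy)-2H-chromene | C[Si](C)(C)OC1=C[C@H](c2ccc(OCc3ccccc3)cc2)Oc2c1ccc(OCc1ccccc1)c2OCc1ccccc1 | intermediate
8 | (2S,3S)-7,8-bis(benzyloxy)-2-[4-(benzyloxy)phenyl]-3-(trimethylsilyloxy)chroman-4-one | O=C1[C@@H](O[Si](C)(C)C)[C@H](c2ccc(OCc3ccccc3)cc2)Oc2c1ccc(OCc1ccccc1)c2OCc1ccccc1 | intermediate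
9 | (2S,3S)-7,8-bis(benzyloxy)-2-[4-(benzyloxy)phenyl]-3-hydroxychroman-4-one | O=C1[C@@H](O)[C@H](c2ccc(OCc3ccccc3)cc2)Oc2c1ccc(OCc1ccccc1)c2OCc1ccccc1 | intermediate
10 | (2S,3R,4S)-7,8-bis(benzyloxy)-2-[4-(benzyloxy)phenyl]chroman-3,4-diol | O[C@H]1c2ccc(OCc3ccccc3)c(OCc3ccccc3)c2O[C@@H](c2ccc(OCc3ccccc3)cc2)[C@@H]1O | intermediate
11 | (2S,3S)-4-(benzylsulfanyl)-7,8-bis(benzyloxy)-2-[4-(benzyloxy)phenyl]chroman-3-ol, C4 epimer mixture | S(Cc1ccccc1)C1c2ccc(OCc3ccccc3)c(OCc3ccccc3)c2O[C@@H](c2ccc(OCc3ccccc3)cc2)[C@@H]1O | intermediate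
12 | 1-[4-(allyloxy)-2,3-dihydroxyphenyl]ethanone | CC(=O)c1ccc(OCC=C)c(O)c1O | intermediate
13 | 1-[4-(allyloxy)-3-(benzyloxy)-2-hydroxyphenyl]ethanone | CC(=O)c1ccc(OCC=C)c(OCc2ccccc2)c1O | intermediate
14 | (E)-1-[4-(allyloxy)-3-(benzyloxy)-2-hydroxyphenyl]-3-(dimethylamino)prop-2-en-1-one | CN(C)/C=C/C(=O)c1ccc(OCC=C)c(OCc2ccccc2)c1O | intermediate
15 | 7-(allyloxy)-8-(benzyloxy)-4H-chromen-4-one | O=c1ccoc2c1ccc(OCC=C)c2OCc1ccccc1 | intermediate
16 | (2S)-7-(allyloxy)-8-(benzyloxy)-2-[4-(benzyloxy)phenyl]chroman-4-one | O=C1C[C@@H](c2ccc(OCc3ccccc3)cc2)Oc2c1ccc(OCC=C)c2OCc1ccccc1 | intermediate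
17 | (2S)-7-(allyloxy)-8-(benzyloxy)-2-[4-(benzyloxy)phenyl]-4-(trimethylsilyloxy)-2H-chromene | C[Si](C)(C)OC1=C[C@@H](c2ccc(OCc3ccccc3)cc2)Oc2c1ccc(OCC=C)c2OCc1ccccc1 | intermediate
18 | (2R,3R)-7-(allyloxy)-8-(benzyloxy)-2-[4-(benzyloxy)phenyl]-3-(trimethylsilyloxy)chroman-4-one | O=C1[C@H](O[Si](C)(C)C)[C@@H](c2ccc(OCc3ccccc3)cc2)Oc2c1ccc(OCC=C)c2OCc1ccccc1 | intermediate
19 | (2R,3R)-7-(allyloxy)-8-(benzyloxy)-2-[4-(benzyloxy)phenyl]-3-hydroxychroman-4-one | O=C1[C@H](O)[C@@H](c2ccc(OCc3ccccc3)cc2)Oc2c1ccc(OCC=C)c2OCc1ccccc1 | intermediate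
20 | (2R,3S,4R)-7-(allyloxy)-8-(benzyloxy)-2-[4-(benzyloxy)phenyl]chroman-3,4-diol | O[C@@H]1c2ccc(OCC=C)c(OCc3ccccc3)c2O[C@H](c2ccc(OCc3ccccc3)cc2)[C@H]1O | intermediate
21 | (2R,3S,4R)-7-(allyloxy)-4,8-bis(benzyloxy)-2-[4-(benzyloxy)phenyl]chroman-3-ol | O(Cc1ccccc1)[C@@H]1c2ccc(OCC=C)c(OCc3ccccc3)c2O[C@H](c2ccc(OCc3ccccc3)cc2)[C@H]1O | intermediate
22 | (2R,4R)-7-(allyloxy)-4,8-bis(benzyloxy)-2-[4-(benzyloxy)phenyl]chroman-3-one | O(Cc1ccccc1)[C@@H]1c2ccc(OCC=C)c(OCc3ccccc3)c2O[C@H](c2ccc(OCc3ccccc3)cc2)C1=O | intermediate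
23 | (2R,3R,4R)-7-(allyloxy)-4,8-bis(benzyloxy)-2-[4-(benzyloxy)phenyl]chroman-3-ol | O(Cc1ccccc1)[C@@H]1c2ccc(OCC=C)c(OCc3ccccc3)c2O[C@H](c2ccc(OCc3ccccc3)cc2)[C@@H]1O | intermediate
24 | (2R,3R,4R)-4,8-bis(benzyloxy)-2-[4-(benzyloxy)phenyl]chroman-3,7-diol | O(Cc1ccccc1)[C@@H]1c2ccc(O)c(OCc3ccccc3)c2O[C@H](c2ccc(OCc3ccccc3)cc2)[C@@H]1O | intermediate
25 | 3-O-[chloro(diisopropyl)silyl] ether of 11 | S(Cc1ccccc1)C1c2ccc(OCc3ccccc3)c(OCc3ccccc3)c2O[C@@H](c2ccc(OCc3ccccc3)cc2)[C@@H]1O[Si](Cl)(C(C)C)C(C)C | intermediate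
26 | diisopropylsilanediyl bis-ether joining O3 of 11 to O7 of 24 | S(Cc1ccccc1)C1c2ccc(OCc3ccccc3)c(OCc3ccccc3)c2O[C@@H](c2ccc(OCc3ccccc3)cc2)[C@@H]1O[Si](C(C)C)(C(C)C)Oc1ccc2c(c1OCc1ccccc1)O[C@H](c1ccc(OCc3ccccc3)cc1)[C@H](O)[C@@H]2OCc1ccccc1 | intermediate
27 | cyclic 3(upper)-O,7(lower)-O-diisopropylsilylene derivative of 28 | c1ccccc1COc1ccc([C@H]2Oc3c(cc([C@@H]4c5ccc(OCc7ccccc7)c(OCc7ccccc7)c5O[C@@H](c5ccc(OCc7ccccc7)cc5)[C@@H]4O6)c(O[Si]6(C(C)C)C(C)C)c3OCc7ccccc7)[C@@H](OCc7ccccc7)[C@H]2O)cc1 | intermediate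
28 | (2R,3R,4R)-4,8-bis(benzyloxy)-2-[4-(benzyloxy)phenyl]-6-{(2S,3R,4R)-7,8-bis(benzyloxy)-2-[4-(benzyloxy)phenyl]-3-hydroxychroman-4-yl}chroman-3,7-diol | c1ccccc1COc1ccc([C@H]2Oc3c(cc([C@@H]4c5ccc(OCc7ccccc7)c(OCc7ccccc7)c5O[C@@H](c5ccc(OCc7ccccc7)cc5)[C@@H]4O)c(O)c3OCc7ccccc7)[C@@H](OCc7ccccc7)[C@H]2O)cc1 | intermediate
29 | ent-oritin-(4α→6)-epioritin-4α-ol, (2R,3R,4R)-6-[(2S,3R,4R)-3,7,8-trihydroxy-2-(4-hydroxyphenyl)chroman-4-yl]-2-(4-hydroxyphenyl)chroman-3,4,7,8-tetrol | Oc1ccc([C@H]2Oc3c(cc([C@@H]4c5ccc(O)c(O)c5O[C@@H](c5ccc(O)cc5)[C@@H]4O)c(O)c3O)[C@@H](O)[C@H]2O)cc1 | target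

**Count and risks**
Total steps: 20. Longest linear sequence: 14 steps (steps 7 to 20, from 1 to 29).

Steps most likely to fail:

1. Step 18. The silaketal may be cleaved, or the cation may be captured intermolecularly or lose the C3 proton, before the seven-membered ring closes. The fallback is the known untethered silver-promoted coupling of a flavan-4-yl thioether with a phenolic flavan: it sets out from thioether 11 and phenol 24 (AgBF4, THF, 0 °C) and comes back to the route at 28, bypassing steps 17 to 19. Without the tether both C4 epimers are expected, so 28 would have to be separated by chromatography from its 3,4-trans C4 epimer F1.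

2. Step 17. Substitution at the hindered silicon may be incomplete or unselective (symmetrical siloxane, hydrolysis of the chlorosilane, silylation of the 3-OH of 24). The fallback builds the second Si–O bond by dehydrogenative coupling instead of chloride displacement: it sets out from 11, which with chlorodiisopropylsilane and imidazole would give the isolable 3-O-(diisopropylsilyl) ether F2, and a NaOH-catalysed cross-dehydrogenative Si–O coupling of the Si–H bond with the phenol of 24 (DMF, 25 to 45 °C) comes back to the route at 26.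

3. Step 10. Aryl transfer to the electron-rich chromone may be slow, the flavanone may ring-open with erosion of enantiopurity, or the allyl ether may react with the aryl-rhodium species. The fallback replaces asymmetric catalysis by resolution: it sets out from acetophenone 13, which with commercial 4-(benzyloxy)benzaldehyde under Claisen–Schmidt conditions (KOH, EtOH) would give the 2'-hydroxychalcone F3. Oxa-Michael ring closure (NaOAc, EtOH, reflux) would give the racemic flavanone F4, and preparative chromatography on a chiral stationary phase comes back to the route at 16, the unwanted (2R)-enantiomer F5 being set aside.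

**Further compounds**
F1 | step 18 | 3,4-trans (upper C4) epimer of 28 | c1ccccc1COc1ccc([C@H]2Oc3c(cc([C@H]4c5ccc(OCc7ccccc7)c(OCc7ccccc7)c5O[C@@H](c5ccc(OCc7ccccc7)cc5)[C@@H]4O)c(O)c3OCc7ccccc7)[C@@H](OCc7ccccc7)[C@H]2O)cc1
F2 | step 17 | 3-O-(diisopropylsilyl) ether of 11 | S(Cc1ccccc1)C1c2ccc(OCc3ccccc3)c(OCc3ccccc3)c2O[C@@H](c2ccc(OCc3ccccc3)cc2)[C@@H]1O[SiH](C(C)C)C(C)C
F3 | step 10 | (E)-1-[4-(allyloxy)-3-(benzyloxy)-2-hydroxyphenyl]-3-[4-(benzyloxy)phenyl]prop-2-en-1-one | O=C(/C=C/c1ccc(OCc2ccccc2)cc1)c1ccc(OCC=C)c(OCc2ccccc2)c1O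
F4 | step 10 | racemic 7-(allyloxy)-8-(benzyloxy)-2-[4-(benzyloxy)phenyl]chroman-4-one | O=C1CC(c2ccc(OCc3ccccc3)cc2)Oc2c1ccc(OCC=C)c2OCc1ccccc1
F5 | step 10 | (2R)-7-(allyloxy)-8-(benzyloxy)-2-[4-(benzyloxy)phenyl]chroman-4-one | O=C1C[C@H](c2ccc(OCc3ccccc3)cc2)Oc2c1ccc(OCC=C)c2OCc1ccccc1
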